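Assumption: the target has no stereocentre and no E/Z-isomeric double bond (each alkene ends in CMe2), so it is achiral and no stereocontrol is needed; the SMILES carry no stereo descriptors.

**Retrosynthetic overview** (ring A = benzo ring of the benzofuran, ring B = pendant aryl ring)
1. Target ⇒ three aryl–prenyl bonds, made last from one tribromo-triol 2-arylbenzofuran whose bromines sit exactly at C7, C2' and C6'.
2. Tribromo-triol ⇒ its ring B dimethyl ether (O-demethylation) ⇒ key disconnection: the furan O1–C2 bond (C–O), closed by 5-endo-dig addition of an ortho-hydroxyl to an alkyne.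
3. ortho-Alkynylphenol ⇒ Sonogashira coupling of 2-bromo-4-iodoresorcinol with 2,6-dibromo-3,5-dimethoxyphenylacetylene.
4. Alkyne ⇐ 3,5-dimethoxybenzaldehyde (double bromination, one-carbon homologation); iodide ⇐ 2-bromoresorcinol (iodination).
5. Ring order: both benzene rings are bought; the furan ring is the only ring made (step 4), and the prenyl groups go on after it.

**Route**

Step 1
Reactants: 1 3,5-dimethoxybenzaldehyde
Product: 3 2,6-dibromo-3,5-dimethoxybenzaldehyde, via 2-bromo-3,5-dimethoxybenzaldehyde 2 (not isolated)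
Conditions: NBS (2.3 equiv), MeCN, rt → 60 °C
Reagents that add atoms: N-bromosuccinimide, O=C1CCC(=O)N1Br
Why: Electrophilic aromatic bromination; C2 and C6 are each ortho to one methoxy and para to the other, so they brominate in turn ahead of the doubly flanked C4, and the aldehyde is untouched.

Step 2
Reactants: 3 2,6-dibromo-3,5-dimethoxybenzaldehyde
Product: 5 2,4-dibromo-3-ethynyl-1,5-dimethoxybenzene, via diazoalkene 4 (not isolated)
Conditions: dimethyl (1-diazo-2-oxopropyl)phosphonate (1.5 equiv), K2CO3 (2.5 equiv), MeOH/THF, 0 °C → rt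
Reagents that add atoms: dimethyl (1-diazo-2-oxopropyl)phosphonate (Ohira–Bestmann reagent), CC(=O)C(=[N+]=[N-])P(=O)(OC)OC
Why: Ohira–Bestmann (Seyferth–Gilbert) homologation; the phosphonate anion formed in the flask olefinates the aldehyde to a diazoalkene that loses N2 and gives the terminal alkyne by 1,2-hydrogen shift, under carbonate conditions that leave the aryl bromides alone.

Step 3
Reactants: 6 2-bromobenzene-1,3-diol (2-bromoresorcinol)
Product: 7 2-bromo-4-iodobenzene-1,3-diol
Conditions: NIS (1.0 equiv), MeCN, −10 → 0 °C, dark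
Reagents that add atoms: N-iodosuccinimide, O=C1CCC(=O)N1I
Why: Electrophilic aromatic iodination at C4 (ortho to one OH, para to the other; C4 and C6 are equivalent and C2 is blocked by bromine), held at one equivalent to avoid the 4,6-diiodide.

Step 4
Reactants: 5 2,4-dibromo-3-ethynyl-1,5-dimethoxybenzene; 7 2-bromo-4-iodobenzene-1,3-diol
Product: 9 7-bromo-2-(2,6-dibromo-3,5-dimethoxyphenyl)-1-benzofuran-6-ol, via alkynylresorcinol 8 (not isolated)
Conditions: PdCl2(PPh3)2 (3 mol %), CuI (5 mol %), Et3N, DMF, degassed, rt then 70 °C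
Reagents that add atoms: none
Why: Sonogashira coupling selective for the C–I bond over the three hindered, electron-rich C–Br bonds, followed in the same flask by copper/amine-promoted 5-endo-dig hydroalkoxylation of the ortho-hydroxy alkyne, which forms the O1–C2 bond and closes the furan ring.

Step 5
Reactants: 9 7-bromo-2-(2,6-dibromo-3,5-dimethoxyphenyl)-1-benzofuran-6-ol
Product: 11 4,6-dibromo-5-(7-bromo-6-hydroxy-1-benzofuran-2-yl)benzene-1,3-diol, via tris(dibromoboranyl) ether 10 (not isolated)
Conditions: BBr3 (6 equiv), CH2Cl2, −78 °C → rt; then MeOH/H2O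
Reagents that add atoms: none
Why: BBr3 O-demethylation (Lewis-acid ether cleavage: oxygen-to-boron coordination, then bromide SN2 at methyl); it is run before any prenyl group is present because ortho-prenylphenols would cyclise to chromans here, while aryl bromides and the benzofuran are inert.

Step 6
Reactants: 11 4,6-dibromo-5-(7-bromo-6-hydroxy-1-benzofuran-2-yl)benzene-1,3-diol; 12 4,4,5,5-tetramethyl-2-(3-methylbut-2-en-1-yl)-1,3,2-dioxaborolane (prenylboronic acid pinacol ester)
Product: 15 5-[6-hydroxy-7-(3-methylbut-2-en-1-yl)-1-benzofuran-2-yl]-4,6-bis(3-methylbut-2-en-1-yl)benzene-1,3-diol, via monoprenyl dibromide 13 (not isolated), via diprenyl monobromide 14 (not isolated)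
Conditions: 12 (6 equiv), Pd(OAc)2 (10 mol %), tBuXPhos (20 mol %), K3PO4 (9 equiv), THF/H2O 4:1, degassed, 60 °C
Reagents that add atoms: none
Why: Proposed new method: a threefold, protecting-group-free, linear-selective Suzuki–Miyaura prenylation of a tris(ortho-bromophenol). Zerovalent palladium carrying the bulky biarylphosphine adds oxidatively into each C–Br bond (expected order: ring A C7 first, then the two more hindered, more electron-rich ring B positions). The phosphate-activated prenylboronate transmetalates (SE2'-type, then σ–π–σ equilibration of the prenyl–palladium). Reductive elimination then occurs from the primary CH2–Pd form, because the bulky ligand and the ortho,ortho'-disubstituted aryl disfavour bond formation at the CMe2 terminus; this puts normal prenyl groups exactly where the bromines were and creates no stereocentre. The closest known reaction type is the ligand-controlled α-selective Suzuki–Miyaura coupling of prenylboronates with single, protected (hetero)aryl halides; it has not been shown on free ortho-bromophenols or threefold in one flask.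

**Compound list**
1 | 3,5-dimethoxybenzaldehyde | COc1cc(OC)cc(C=O)c1 | starting material
2 | 2-bromo-3,5-dimethoxybenzaldehyde | COc1cc(OC)c(Br)c(C=O)c1 | intermediate
3 | 2,6-dibromo-3,5-dimethoxybenzaldehyde | COc1cc(OC)c(Br)c(C=O)c1Br | intermediate
4 | 2,4-dibromo-3-(2-diazoethenyl)-1,5-dimethoxybenzene | COc1cc(OC)c(Br)c(C=C=[N+]=[N-])c1Br | intermediate
5 | 2,4-dibromo-3-ethynyl-1,5-dimethoxybenzene | COc1cc(OC)c(Br)c(C#C)c1Br | intermediate
6 | 2-bromobenzene-1,3-diol (2-bromoresorcinol) | Oc1cccc(O)c1Br | starting material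
7 | 2-bromo-4-iodobenzene-1,3-diol | Oc1ccc(I)c(O)c1Br | intermediate
8 | 2-bromo-4-[(2,6-dibromo-3,5-dimethoxyphenyl)ethynyl]benzene-1,3-diol | COc1cc(OC)c(Br)c(C#Cc2ccc(O)c(Br)c2O)c1Br | intermediate
9 | 7-bromo-2-(2,6-dibromo-3,5-dimethoxyphenyl)-1-benzofuran-6-ol | COc1cc(OC)c(Br)c(-c2cc3ccc(O)c(Br)c3o2)c1Br | intermediate
10 | 7-bromo-2-[2,6-dibromo-3,5-bis(dibromoboranyloxy)phenyl]-6-(dibromoboranyloxy)-1-benzofuran | BrB(Br)Oc1cc(OB(Br)Br)c(Br)c(-c2cc3ccc(OB(Br)Br)c(Br)c3o2)c1Br | intermediate
11 | 4,6-dibromo-5-(7-bromo-6-hydroxy-1-benzofuran-2-yl)benzene-1,3-diol | Oc1cc(O)c(Br)c(-c2cc3ccc(O)c(Br)c3o2)c1Br | intermediate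
12 | 4,4,5,5-tetramethyl-2-(3-methylbut-2-en-1-yl)-1,3,2-dioxaborolane | CC(C)=CCB1OC(C)(C)C(C)(C)O1 | starting material
13 | 4,6-dibromo-5-[6-hydroxy-7-(3-methylbut-2-en-1-yl)-1-benzofuran-2-yl]benzene-1,3-diol | CC(C)=CCc1c(O)ccc2cc(-c3c(Br)c(O)cc(O)c3Br)oc12 | intermediate
14 | 4-bromo-5-[6-hydroxy-7-(3-methylbut-2-en-1-yl)-1-benzofuran-2-yl]-6-(3-methylbut-2-en-1-yl)benzene-1,3-diol | CC(C)=CCc1c(O)ccc2cc(-c3c(Br)c(O)cc(O)c3CC=C(C)C)oc12 | intermediate
15 | 5-[6-hydroxy-7-(3-methylbut-2-en-1-yl)-1-benzofuran-2-yl]-4,6-bis(3-methylbut-2-en-1-yl)benzene-1,3-diol | CC(C)=CCc1c(O)cc(O)c(CC=C(C)C)c1-c1cc2ccc(O)c(CC=C(C)C)c2o1 | target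

**Step count and risks**

Total steps: 6. Longest linear sequence: 5 (steps 1, 2, 4, 5, 6); step 3 is the one-step side branch.

The three steps most likely to fail, each with one fallback:

First, step 6, the proposed new step. The triphenoxide may undergo oxidative addition too slowly, the two ring B bromides are flanked on both sides, and protodebromination or some branched (reverse-prenyl) coupling could erode the yield. The fallback uses known chemistry, sets out from 11 and comes back at 15. Compound 11 is protected with chloromethyl methyl ether and i-Pr2NEt in CH2Cl2 to give 7-bromo-2-[2,6-dibromo-3,5-bis(methoxymethoxy)phenyl]-6-(methoxymethoxy)-1-benzofuran F1. This undergoes the established linear-selective Negishi coupling with prenylzinc bromide (Me2C=CHCH2ZnBr, Pd(OAc)2/CPhos, THF, rt) to give 6-(methoxymethoxy)-2-[3,5-bis(methoxymethoxy)-2,6-bis(3-methylbut-2-en-1-yl)phenyl]-7-(3-methylbut-2-en-1-yl)-1-benzofuran F2. Mild acetal cleavage (HCl in MeOH, rt to 40 °C, short contact to avoid chroman formation) then gives 15.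

Second, step 4. The free, electron-rich iodoresorcinol may couple sluggishly or oxidise, the alkyne may homocouple, and ring closure may lag. The fallback separates coupling from ring closure on a protected phenol; it sets out from 7 and 5 and comes back at 9. Compound 7 is acetylated (Ac2O, pyridine) to 2-bromo-4-iodo-1,3-phenylene diacetate F3, a more reactive and stable electrophile. Sonogashira coupling of this with 5 (PdCl2(PPh3)2, CuI, Et3N, THF, rt) gives 2-bromo-4-[(2,6-dibromo-3,5-dimethoxyphenyl)ethynyl]-1,3-phenylene diacetate F4. Treatment with Cs2CO3 in MeOH/DMF at 60 °C removes both acetates, and the freed phenoxide adds 5-endo-dig to the alkyne to give 9.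

Third, step 2. The aldehyde is flanked by two bromines and the diazo olefination may stall. The fallback replaces diazo homologation with olefination, bromination and double elimination; it sets out from 3 and comes back at 5. Wittig methylenation of 3 (Ph3P=CH2 from methyltriphenylphosphonium bromide and KOtBu, THF) gives 2,4-dibromo-3-ethenyl-1,5-dimethoxybenzene F5. Addition of Br2 (CH2Cl2, −78 °C) gives racemic 2,4-dibromo-3-(1,2-dibromoethyl)-1,5-dimethoxybenzene F6. Double dehydrobromination with KOtBu in THF then gives 5.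

**Further compounds**
F1 | step 6 | 7-bromo-2-[2,6-dibromo-3,5-bis(methoxymethoxy)phenyl]-6-(methoxymethoxy)-1-benzofuran | COCOc1cc(OCOC)c(Br)c(-c2cc3ccc(OCOC)c(Br)c3o2)c1Br
F2 | step 6 | 6-(methoxymethoxy)-2-[3,5-bis(methoxymethoxy)-2,6-bis(3-methylbut-2-en-1-yl)phenyl]-7-(3-methylbut-2-en-1-yl)-1-benzofuran | COCOc1cc(OCOC)c(CC=C(C)C)c(-c2cc3ccc(OCOC)c(CC=C(C)C)c3o2)c1CC=C(C)C
F3 | step 4 | 2-bromo-4-iodo-1,3-phenylene diacetate | CC(=O)Oc1ccc(I)c(OC(C)=O)c1Br
F4 | step 4 | 2-bromo-4-[(2,6-dibromo-3,5-dimethoxyphenyl)ethynyl]-1,3-phenylene diacetate | COc1cc(OC)c(Br)c(C#Cc2ccc(OC(C)=O)c(Br)c2OC(C)=O)c1Br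
F5 | step 2 | 2,4-dibromo-3-ethenyl-1,5-dimethoxybenzene | COc1cc(OC)c(Br)c(C=C)c1Br
F6 | step 2 | 2,4-dibromo-3-(1,2-dibromoethyl)-1,5-dimethoxybenzene (racemic) | COc1cc(OC)c(Br)c(C(Br)CBr)c1Br
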